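**Retrosynthetic overview**

1. The tetronic acid ring is the only ring made (the furan is bought as 3-bromofuran). It is closed last by Dieckmann cyclisation of enol propanoate 24, not by the usual tetronate aldol/dehydration, which favours the Z-ylidene.
2. The (5E) geometry is fixed mechanistically: ynoate 21 → syn-hydrostannation/iodination (chain cis to CO2Me) → stereoretentive Cu C–O coupling with propanoate.
3. Ynoate 21 comes from the CH2CHO terminus of dienal 17 (nonaflation–elimination to the alkyne, then ClCO2Me).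
4. The (E,Z)-diene is made by Suzuki–Miyaura union of (E)-alkenylboronate 14 (Takai–Utimoto) with (Z)-alkenyl iodide 9 (Normant carbocupration of propyne).
5. Both methyl stereocentres are set in one step by iridium-catalysed double asymmetric hydrogenation of achiral (2E,6E)-8-hydroxygeranyl acetate 11.

Assumption: the target is taken exactly as the SMILES encodes it, i.e. the (5E)-alkylidene tetronic acid (side chain on the side of C4–OH) with 2′R, 6′S, 7′E, 9′Z, and the ligand antipode written in step 5 is taken to be the one that turns (E)-geranyl-type olefins into the 3R series.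

**Route**

Step 1
Reactants: 1 3-bromofuran; 2 oxetane
Product: 4 3-(furan-3-yl)propan-1-ol, via furan-3-yllithium 3 (not isolated)
Conditions: n-BuLi, THF, −78 °C; then 2, BF3·OEt2, −78 °C
Reagents that add atoms: none
Why: Bromine–lithium exchange gives 3-furyllithium, which is configurationally and positionally stable at −78 °C and opens the BF3-activated oxetane by SN2 ring opening to deliver the three-carbon tether in one step.

Step 2
Reactants: 4 3-(furan-3-yl)propan-1-ol
Product: 5 3-(3-bromopropyl)furan
Conditions: CBr4, PPh3, CH2Cl2, 0 °C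
Reagents that add atoms: carbon tetrabromide, BrC(Br)(Br)Br
Why: Appel reaction, an SN2 displacement of the primary alkoxyphosphonium ion under neutral conditions that the furan tolerates.

Step 3
Reactants: 5 3-(3-bromopropyl)furan; 6 propyne
Product: 9 3-[(4Z)-5-iodo-4-methylpent-4-en-1-yl]furan, via Grignard reagent 7 (not isolated), via alkenylcopper 8 (not isolated)
Conditions: Mg, Et2O, rt; CuBr·SMe2 (1 equiv), Et2O/Me2S, −45 °C; 6, −25 °C; then I2, THF, −50 → 0 °C
Reagents that add atoms: iodine, II
Why: Normant carbocupration adds RCu·MgBr2 syn across propyne with the alkyl group on the internal carbon, and iodinolysis of the alkenylcopper occurs with retention, so the iodide is formed cis to the chain (Z).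

Step 4
Reactants: 10 geranyl acetate
Product: 11 (2E,6E)-8-hydroxy-3,7-dimethylocta-2,6-dien-1-yl acetate
Conditions: SeO2 (0.2 equiv), t-BuOOH (3 equiv), CH2Cl2, rt
Reagents that add atoms: tert-butyl hydroperoxide, CC(C)(C)OO
Why: Selenium dioxide-catalysed allylic oxidation (ene reaction then [2,3]-sigmatropic shift, SeO2 recycled by t-BuOOH) attacks the electron-richer terminal olefin at its (E)-methyl group and leaves the acetate-deactivated 2,3-olefin untouched.

Step 5
Reactants: 11 (2E,6E)-8-hydroxy-3,7-dimethylocta-2,6-dien-1-yl acetate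
Product: 12 (3R,7S)-8-hydroxy-3,7-dimethyloctyl acetate
Conditions: H2 (50 bar), [Ir(cod)(L)][B(C6H3(CF3)2)4] (1 mol %, L = (S)-7-[(di-o-tolylphosphanyl)oxy]-2-phenyl-6,7-dihydro-5H-cyclopenta[b]pyridine), CH2Cl2, rt
Reagents that add atoms: none
Why: Iridium N,P-ligand-catalysed asymmetric hydrogenation of trisubstituted olefins (the reaction class that reduces farnesol and tocotrienyl esters olefin by olefin with high selectivity) is used twice in one pot: both (E)-olefins point the same way along the chain, so one catalyst antipode adds H2 to the same enantioface of each and creates C3 (R) and C7 (S) from achiral 11.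

Step 6
Reactants: 12 (3R,7S)-8-hydroxy-3,7-dimethyloctyl acetate
Product: 13 (3R,7S)-3,7-dimethyl-8-oxooctyl acetate
Conditions: Dess–Martin periodinane, CH2Cl2, 0 °C; used crude
Reagents that add atoms: none
Why: Dess–Martin oxidation stops at the aldehyde under near-neutral conditions and does not epimerise the α-methyl centre when 13 is used at once without chromatography.

Step 7
Reactants: 13 (3R,7S)-3,7-dimethyl-8-oxooctyl acetate
Product: 14 (3R,7S,8E)-3,7-dimethyl-9-(4,4,5,5-tetramethyl-1,3,2-dioxaborolan-2-yl)non-8-en-1-yl acetate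
Conditions: CrCl2 (8 equiv), Cl2CHB(pin) (2 equiv), LiI (4 equiv), THF, rt
Reagents that add atoms: 2-(dichloromethyl)-4,4,5,5-tetramethyl-1,3,2-dioxaborolane, ClC(Cl)B1OC(C)(C)C(C)(C)O1
Why: Takai–Utimoto boron olefination, in which the geminal dichromium species from the dihalomethylboronate adds to the aldehyde and eliminates to the (E)-alkenylboronate without touching the acetate or the α-stereocentre.

Step 8
Reactants: 14 (3R,7S,8E)-3,7-dimethyl-9-(4,4,5,5-tetramethyl-1,3,2-dioxaborolan-2-yl)non-8-en-1-yl acetate; 9 3-[(4Z)-5-iodo-4-methylpent-4-en-1-yl]furan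
Product: 16 (3R,7S,8E,10Z)-14-(furan-3-yl)-3,7,11-trimethyltetradeca-8,10-dien-1-ol, via dienyl acetate 15 (not isolated)
Conditions: Pd(dppf)Cl2 (5 mol %), K2CO3 (4 equiv), THF/MeOH/H2O, 45 °C
Reagents that add atoms: none
Why: Suzuki–Miyaura coupling proceeds with retention at both sp2 carbons, so the (8E,10Z)-diene is assembled stereospecifically, and the methanolic carbonate then cleaves the primary acetate in the same pot by transesterification.

Step 9
Reactants: 16 (3R,7S,8E,10Z)-14-(furan-3-yl)-3,7,11-trimethyltetradeca-8,10-dien-1-ol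
Product: 17 (3R,7S,8E,10Z)-14-(furan-3-yl)-3,7,11-trimethyltetradeca-8,10-dienal
Conditions: Dess–Martin periodinane, CH2Cl2, 0 °C
Reagents that add atoms: none
Why: Dess–Martin oxidation of the primary alcohol is chemoselective beside the diene and the furan, and the β-methyl centre of 17 cannot enolise.

Step 10
Reactants: 17 (3R,7S,8E,10Z)-14-(furan-3-yl)-3,7,11-trimethyltetradeca-8,10-dienal
Product: 19 3-[(4Z,6E,8S,12R)-4,8,12-trimethyltetradeca-4,6-dien-13-yn-1-yl]furan, via enol nonaflate 18 (not isolated)
Conditions: C4F9SO2F (1.2 equiv), phosphazene base P2-Et (2.5 equiv), DMF, −20 °C → rt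
Reagents that add atoms: none
Why: One-pot nonaflation–elimination, in which the phosphazene base enolises the aldehyde, the enolate is O-sulfonylated by C4F9SO2F and a second equivalent of base eliminates nonaflate (E2) to the terminal alkyne; the stereocentre is β to the carbonyl, is never part of the enolate and becomes the propargylic centre unchanged.

Step 11
Reactants: 19 3-[(4Z,6E,8S,12R)-4,8,12-trimethyltetradeca-4,6-dien-13-yn-1-yl]furan
Product: 21 methyl (4R,8S,9E,11Z)-15-(furan-3-yl)-4,8,12-trimethylpentadeca-9,11-dien-2-ynoate, via lithium acetylide 20 (not isolated)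
Conditions: n-BuLi (1.05 equiv), THF, −78 °C; then ClCO2Me, −78 → 0 °C
Reagents that add atoms: methyl chloroformate, COC(=O)Cl
Why: Deprotonation of the terminal alkyne and C-acylation of the lithium acetylide with a chloroformate, run at −78 °C where n-BuLi does not metalate the furan.

Step 12
Reactants: 21 methyl (4R,8S,9E,11Z)-15-(furan-3-yl)-4,8,12-trimethylpentadeca-9,11-dien-2-ynoate
Product: 23 methyl (2E,4R,8S,9E,11Z)-15-(furan-3-yl)-2-iodo-4,8,12-trimethylpentadeca-2,9,11-trienoate, via vinylstannane 22 (not isolated)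
Conditions: Bu3SnH (1.05 equiv, slow addition), Pd(PPh3)4 (3 mol %), THF, 0 °C; then I2 (to persistent colour, ca. 1.2 equiv), −78 → 0 °C, dark
Reagents that add atoms: iodine, II
Why: Palladium-catalysed hydrostannation of a 2-alkynoate is a syn addition that puts tin α to the ester (directed by the ester and the branched γ-carbon), so the alkyl chain ends up cis to CO2Me, and iododestannylation then occurs with retention, which fixes the future (5E)-ylidene geometry.

Step 13
Reactants: 23 methyl (2E,4R,8S,9E,11Z)-15-(furan-3-yl)-2-iodo-4,8,12-trimethylpentadeca-2,9,11-trienoate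
Product: 24 methyl (2E,4R,8S,9E,11Z)-15-(furan-3-yl)-4,8,12-trimethyl-2-(propanoyloxy)pentadeca-2,9,11-trienoate
Conditions: EtCO2Cs (2 equiv), CuI (20 mol %), trans-N,N′-dimethylcyclohexane-1,2-diamine (40 mol %), 1,4-dioxane, 60 °C, dark
Reagents that add atoms: cesium propanoate, CCC(=O)[O-].[Cs+]
Why: Proposed new method: an Ullmann-type copper-catalysed C(sp2)–O coupling of the electron-poor alkenyl iodide with a carboxylate, expected to run by oxidative addition of the diamine-ligated copper carboxylate into the C–I bond and C–O reductive elimination with retention of olefin geometry, the closest known reactions being the copper/diamine-catalysed intramolecular O-vinylation of carboxylic acids to enol lactones and the Goldberg-type N-vinylation of amides with alkenyl iodides.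

Step 14
Reactants: 24 methyl (2E,4R,8S,9E,11Z)-15-(furan-3-yl)-4,8,12-trimethyl-2-(propanoyloxy)pentadeca-2,9,11-trienoate
Product: 25 (5E)-5-[(2R,6S,7E,9Z)-13-(furan-3-yl)-2,6,10-trimethyltrideca-7,9-dien-1-ylidene]-4-hydroxy-3-methylfuran-2(5H)-one
Conditions: LiN(SiMe3)2 (2.5 equiv), THF, −78 → −30 °C; then 1 M HCl, 0 °C, dark
Reagents that add atoms: none
Why: Dieckmann (intramolecular Claisen) cyclisation, in which the propanoate enolate attacks the adjacent methyl ester in a 5-exo-trig mode and loss of methoxide gives the stable tetronate anion; the enol C=C is not involved, so the E geometry from step 12 and both stereocentres are carried into the target.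

**Compound list**

1 | 3-bromofuran | Brc1ccoc1 | starting material
2 | oxetane | C1COC1 | starting material
3 | furan-3-yllithium | [Li]c1ccoc1 | intermediate
4 | 3-(furan-3-yl)propan-1-ol | OCCCc1ccoc1 | intermediate
5 | 3-(3-bromopropyl)furan | BrCCCc1ccoc1 | intermediate
6 | propyne | CC#C | starting material
7 | [3-(furan-3-yl)propyl]magnesium bromide | Br[Mg]CCCc1ccoc1 | intermediate
8 | [(1Z)-5-(furan-3-yl)-2-methylpent-1-en-1-yl]copper (as its MgBr2 complex) | [Cu]/C=C(/C)CCCc1ccoc1 | intermediate
9 | 3-[(4Z)-5-iodo-4-methylpent-4-en-1-yl]furan | I/C=C(/C)CCCc1ccoc1 | intermediate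
10 | geranyl acetate, (2E)-3,7-dimethylocta-2,6-dien-1-yl acetate | CC(=O)OC/C=C(\C)CCC=C(C)C | starting material
11 | (2E,6E)-8-hydroxy-3,7-dimethylocta-2,6-dien-1-yl acetate | CC(=O)OC/C=C(\C)CC/C=C(\C)CO | intermediate
12 | (3R,7S)-8-hydroxy-3,7-dimethyloctyl acetate | CC(=O)OCC[C@H](C)CCC[C@H](C)CO | intermediate
13 | (3R,7S)-3,7-dimethyl-8-oxooctyl acetate | CC(=O)OCC[C@H](C)CCC[C@H](C)C=O | intermediate
14 | (3R,7S,8E)-3,7-dimethyl-9-(4,4,5,5-tetramethyl-1,3,2-dioxaborolan-2-yl)non-8-en-1-yl acetate | CC(=O)OCC[C@H](C)CCC[C@H](C)/C=C/B1OC(C)(C)C(C)(C)O1 | intermediate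
15 | (3R,7S,8E,10Z)-14-(furan-3-yl)-3,7,11-trimethyltetradeca-8,10-dien-1-yl acetate | CC(=O)OCC[C@H](C)CCC[C@H](C)/C=C/C=C(/C)CCCc1ccoc1 | intermediate
16 | (3R,7S,8E,10Z)-14-(furan-3-yl)-3,7,11-trimethyltetradeca-8,10-dien-1-ol | OCC[C@H](C)CCC[C@H](C)/C=C/C=C(/C)CCCc1ccoc1 | intermediate
17 | (3R,7S,8E,10Z)-14-(furan-3-yl)-3,7,11-trimethyltetradeca-8,10-dienal | O=CC[C@H](C)CCC[C@H](C)/C=C/C=C(/C)CCCc1ccoc1 | intermediate
18 | (3R,7S,8E,10Z)-14-(furan-3-yl)-3,7,11-trimethyltetradeca-1,8,10-trien-1-yl nonafluorobutane-1-sulfonate (1E/1Z mixture) | FC(F)(F)C(F)(F)C(F)(F)C(F)(F)S(=O)(=O)OC=C[C@H](C)CCC[C@H](C)/C=C/C=C(/C)CCCc1ccoc1 | intermediate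
19 | 3-[(4Z,6E,8S,12R)-4,8,12-trimethyltetradeca-4,6-dien-13-yn-1-yl]furan | C#C[C@H](C)CCC[C@H](C)/C=C/C=C(/C)CCCc1ccoc1 | intermediate
20 | lithium acetylide of 19, [(3R,7S,8E,10Z)-14-(furan-3-yl)-3,7,11-trimethyltetradeca-8,10-dien-1-yn-1-yl]lithium | [Li]C#C[C@H](C)CCC[C@H](C)/C=C/C=C(/C)CCCc1ccoc1 | intermediate
21 | methyl (4R,8S,9E,11Z)-15-(furan-3-yl)-4,8,12-trimethylpentadeca-9,11-dien-2-ynoate | COC(=O)C#C[C@H](C)CCC[C@H](C)/C=C/C=C(/C)CCCc1ccoc1 | intermediate
22 | methyl (2E,4R,8S,9E,11Z)-15-(furan-3-yl)-4,8,12-trimethyl-2-(tributylstannyl)pentadeca-2,9,11-trienoate | COC(=O)/C(=C\[C@H](C)CCC[C@H](C)/C=C/C=C(/C)CCCc1ccoc1)[Sn](CCCC)(CCCC)CCCC | intermediate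
23 | methyl (2E,4R,8S,9E,11Z)-15-(furan-3-yl)-2-iodo-4,8,12-trimethylpentadeca-2,9,11-trienoate | COC(=O)/C(I)=C\[C@H](C)CCC[C@H](C)/C=C/C=C(/C)CCCc1ccoc1 | intermediate
24 | methyl (2E,4R,8S,9E,11Z)-15-(furan-3-yl)-4,8,12-trimethyl-2-(propanoyloxy)pentadeca-2,9,11-trienoate | COC(=O)/C(OC(=O)CC)=C\[C@H](C)CCC[C@H](C)/C=C/C=C(/C)CCCc1ccoc1 | intermediate
25 | (5E)-5-[(2R,6S,7E,9Z)-13-(furan-3-yl)-2,6,10-trimethyltrideca-7,9-dien-1-ylidene]-4-hydroxy-3-methylfuran-2(5H)-one | CC1=C(O)/C(=C\[C@H](C)CCC[C@H](C)/C=C/C=C(/C)CCCc2ccoc2)OC1=O | target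

**Step count**

Total: 14 steps (3 for the furan fragment, 11 in the main line). Longest linear sequence: 11 steps (10 → 25, steps 4 to 14).

**Three steps most likely to fail, with fallbacks**

Step 13 is the least precedented step: the intermolecular C–O coupling may be slow, or the iodide may lose its geometry through reversible conjugate addition of carboxylate or iodide. The fallback sets out from 23 and makes the same C–O bond intramolecularly, which is the known mode. Crossed Claisen condensation of 23 with the lithium enolate of tert-butyl propanoate (LiN(iPr)2, THF, −78 °C, 2.2 equiv) gives the β-keto ester tert-butyl (2RS,4E,6R,10S,11E,13Z)-17-(furan-3-yl)-4-iodo-2,6,10,14-tetramethyl-3-oxoheptadeca-4,11,13-trienoate F2. CF3CO2H in CH2Cl2 at 0 °C then gives (2RS,4E,6R,10S,11E,13Z)-17-(furan-3-yl)-4-iodo-2,6,10,14-tetramethyl-3-oxoheptadeca-4,11,13-trienoic acid F3. F3 is cyclised at once as its potassium salt (CuI 10 mol %, trans-N,N′-dimethylcyclohexane-1,2-diamine, K2CO3, 1,4-dioxane, 40 °C) by stereoretentive O-vinylation. This comes back to the route at 25 and makes step 14 unnecessary.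

Step 5 carries the stereochemical risk: the olefin next to the free CH2OH may be reduced with lower selectivity than the acetate-bearing one, or may isomerise to the aldehyde. The fallback sets out from 11 and reduces the two olefins one at a time with two catalyst types. Ru(OAc)2[(S)-BINAP] (the antipode that gives 7S), H2 (50 bar), MeOH hydrogenates only the olefin carrying the free allylic hydroxyl, by hydroxyl direction; the allylic acetate olefin is inert to this catalyst. This gives (2E,7S)-8-hydroxy-3,7-dimethyloct-2-en-1-yl acetate F1, whose purity at C7 can be checked on its own. The remaining olefin of F1 is then reduced with the iridium catalyst of step 5, and the route is rejoined at 12.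

Step 14 may suffer from loss of methylketene from the enol ester enolate (E1cB) or from deprotonation at the allylic stereocentre. The fallback sets out from 23 and generates the same enolate without a Brønsted base. Coupling of 23 with CH2=CHCO2Cs under the conditions of step 13 gives the enol acrylate methyl (2E,4R,8S,9E,11Z)-2-(acryloyloxy)-15-(furan-3-yl)-4,8,12-trimethylpentadeca-2,9,11-trienoate F4. Treatment of F4 with [(Ph3P)CuH]6 (toluene, −40 → 0 °C) delivers hydride to the unhindered acrylate terminus only. The copper enolate so formed is the propanoate enolate of step 14 and closes the ring by reductive Dieckmann cyclisation, by analogy with copper hydride reductive aldol cyclisations. Work-up with cold 1 M HCl gives 25, where the route is rejoined.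

**Further compounds**

F1 | step 5 | (2E,7S)-8-hydroxy-3,7-dimethyloct-2-en-1-yl acetate | CC(=O)OC/C=C(\C)CCC[C@H](C)CO
F2 | step 13 | tert-butyl (2RS,4E,6R,10S,11E,13Z)-17-(furan-3-yl)-4-iodo-2,6,10,14-tetramethyl-3-oxoheptadeca-4,11,13-trienoate | CC(C)(C)OC(=O)C(C)C(=O)/C(I)=C\[C@H](C)CCC[C@H](C)/C=C/C=C(/C)CCCc1ccoc1
F3 | step 13 | (2RS,4E,6R,10S,11E,13Z)-17-(furan-3-yl)-4-iodo-2,6,10,14-tetramethyl-3-oxoheptadeca-4,11,13-trienoic acid | OC(=O)C(C)C(=O)/C(I)=C\[C@H](C)CCC[C@H](C)/C=C/C=C(/C)CCCc1ccoc1
F4 | step 14 | methyl (2E,4R,8S,9E,11Z)-2-(acryloyloxy)-15-(furan-3-yl)-4,8,12-trimethylpentadeca-2,9,11-trienoate | COC(=O)/C(OC(=O)C=C)=C\[C@H](C)CCC[C@H](C)/C=C/C=C(/C)CCCc1ccoc1
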